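The ester C–O bond is made late; the terpinen-4-ol half is built around its quaternary carbinol carbon (C1 of the 1-isopropyl-4-methylcyclohex-3-ene ring), treated as the α-carbon of a latent α-hydroxy acid whose carboxyl is the masked isopropyl group. In the key step the enolate of a chiral 5-allyl-2-tert-butyl-1,3-dioxolan-4-one (from D-allylglycine) is alkylated by 3-methylbut-3-enyl triflate anti to tert-butyl (ring bond C1–C6, quaternary stereocentre), and the resulting diene is closed in the same flask by metathesis (ring alkene C3=C4), giving a spirocyclic cyclohexene. Carboxyl-to-isopropyl conversion, acylation and double prenylation finish the route.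

Key step: step 4

Remark on the chemistry: ring positions follow 1-isopropyl-4-methylcyclohex-3-en-1-yl (C1 = carbinol carbon); the key step is run as one flask operation without isolating the diene.

Step 1
Reactants: 1 D-allylglycine, (2R)-2-aminopent-4-enoic acid
Product: 2 (2R)-2-hydroxypent-4-enoic acid
Conditions: NaNO2, 1 M H2SO4 (aq), 0 °C → rt
Reagents that add atoms: water (O)
Why: Diazotisation of the α-amino acid and hydrolysis with neighbouring-group participation of the carboxylate (double inversion) should replace NH2 by OH with net retention, so the (R) centre is taken over from the amino acid.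

Step 2
Reactants: 2 (2R)-2-hydroxypent-4-enoic acid, 3 pivalaldehyde
Product: 4 (2R,5R)-2-tert-butyl-5-(prop-2-en-1-yl)-1,3-dioxolan-4-one (cis)
Conditions: TsOH (cat.), H2SO4 (cat.), pentane, reflux, Dean–Stark; cis isomer by chromatography
Reagents that add atoms: none
Why: Acid-catalysed acetalisation with azeotropic removal of water should give the dioxolanone with the new acetal centre preferentially cis to the allyl group (control by the C5 centre, minor trans isomer removed), which stores the chirality for self-regeneration of the stereocentre.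

Step 3
Reactants: 5 3-methylbut-3-en-1-ol
Product: 6 3-methylbut-3-en-1-yl trifluoromethanesulfonate
Conditions: Tf2O, 2,6-lutidine, CH2Cl2, −78 °C; used at once
Reagents that add atoms: triflic anhydride (O=S(=O)(OS(=O)(=O)C(F)(F)F)C(F)(F)F)
Why: O-Sulfonylation of the primary homoallylic alcohol should give a primary alkyl triflate that is reactive enough to alkylate a hindered ester enolate at −78 °C.

Step 4
Reactants: 4 (2R,5R)-2-tert-butyl-5-(prop-2-en-1-yl)-1,3-dioxolan-4-one, 6 3-methylbut-3-en-1-yl trifluoromethanesulfonate
Product: 9 (2R,5R)-2-tert-butyl-8-methyl-1,3-dioxaspiro[4.5]dec-7-en-4-one, via lithium dioxolanone enolate 7 (not isolated), via alkylated diene 8 (not isolated)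
Conditions: LDA, THF, −78 °C; 6, −78 → −30 °C; evaporate, CH2Cl2, (H2IMes)(PCy3)Cl2Ru=CHPh (5 mol%), 40 °C, same flask
Reagents that add atoms: none
Why: LDA removes the C5 proton of 4 to give the planar enolate 7, whose only stereocentre is the acetal carbon C2; SN2 attack of C5 on the primary triflate from the face anti to tert-butyl forges the bond between the future carbinol carbon (cyclohexene C1) and C6 and regenerates the quaternary centre with overall retention (self-regeneration of stereocentres). After removal of THF and diisopropylamine the Ru alkylidene loads on the monosubstituted allyl terminus, and [2+2] cycloaddition/cycloreversion with the 1,1-disubstituted alkene closes the ring with loss of ethene, creating the trisubstituted C3=C4 bond. The closest known reaction types are the alkylation of 2-tert-butyl-1,3-dioxolan-4-one enolates to α,α-disubstituted α-hydroxy acid derivatives and the ring-closing metathesis of 1,7-dienes to 1-methylcyclohexenes. The six-membered carbocycle closes by ring-closing metathesis at the spiro carbon, where gem-disubstitution favours cyclisation over oligomerisation and only the cis ring alkene can form. The single new stereocentre (spiro C5, R) is controlled by the acetal tert-butyl group, and the metathesis does not touch it. The step needs C- over O-alkylation (lithium enolate in THF), anti facial attack (tert-butyl shielding) and substitution over elimination of the triflate (low temperature).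

Step 5
Reactants: 9 (2R,5R)-2-tert-butyl-8-methyl-1,3-dioxaspiro[4.5]dec-7-en-4-one
Product: 10 1-[(1R)-1-hydroxy-4-methylcyclohex-3-en-1-yl]ethan-1-one
Conditions: MeLi (1.05 equiv), Et2O/THF, −78 °C; aq NH4Cl at −78 °C
Reagents that add atoms: methyllithium ([Li]C)
Why: A single addition of methyllithium to the lactone carbonyl at −78 °C followed by cold aqueous quench should release the methyl ketone and pivalaldehyde (acyl substitution of a lactone that stops at the ketone), leaving the quaternary centre untouched.

Step 6
Reactants: 10 1-[(1R)-1-hydroxy-4-methylcyclohex-3-en-1-yl]ethan-1-one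
Product: 11 (1R)-4-methyl-1-(prop-1-en-2-yl)cyclohex-3-en-1-ol
Conditions: Ph3PCH3Br, KOtBu (3 equiv each), THF, 0 → 60 °C
Reagents that add atoms: methyltriphenylphosphonium bromide (C[P+](c1ccccc1)(c1ccccc1)c1ccccc1.[Br-])
Why: Wittig methylenation with excess non-stabilised ylide should convert the hindered methyl ketone into the isopropenyl group in the presence of the free tertiary hydroxyl.

Step 7
Reactants: 11 (1R)-4-methyl-1-(prop-1-en-2-yl)cyclohex-3-en-1-ol
Product: 12 (1R)-4-methyl-1-(propan-2-yl)cyclohex-3-en-1-ol, (R)-terpinen-4-ol
Conditions: H2 (1 atm), RhCl(PPh3)3 (5 mol%), benzene, rt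
Reagents that add atoms: none
Why: Homogeneous hydrogenation with RhCl(PPh3)3 should reduce the 1,1-disubstituted isopropenyl alkene much faster than the trisubstituted ring alkene (as in the selective reduction of limonene) and without hydrogenolysis of the allylic C–O bond.

Step 8
Reactants: 13 3,5-dibromo-4-methoxybenzoic acid
Product: 14 3,5-dibromo-4-methoxybenzoyl chloride
Conditions: (COCl)2, DMF (cat.), CH2Cl2, 0 °C → rt
Reagents that add atoms: oxalyl chloride (ClC(=O)C(=O)Cl)
Why: Vilsmeier-type activation of the benzoic acid should give the acyl chloride with loss of CO, CO2 and HCl.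

Step 9
Reactants: 12 (R)-terpinen-4-ol, 14 3,5-dibromo-4-methoxybenzoyl chloride
Product: 16 (1R)-4-methyl-1-(propan-2-yl)cyclohex-3-en-1-yl 3,5-dibromo-4-methoxybenzoate, via lithium terpinen-4-olate 15 (not isolated)
Conditions: n-BuLi (1.0 equiv), THF, −78 → 0 °C; then 14, 0 °C → rt
Reagents that add atoms: none
Why: Irreversible deprotonation of the hindered tertiary alcohol and O-acylation of the alkoxide by the aroyl chloride (addition–elimination) is the reliable way to esterify a tertiary alcohol, and the stereocentre is not involved.

Step 10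
Reactants: 16 (1R)-4-methyl-1-(propan-2-yl)cyclohex-3-en-1-yl 3,5-dibromo-4-methoxybenzoate, 17 tributyl(3-methylbut-2-en-1-yl)stannane
Product: 18 (1R)-4-methyl-1-(propan-2-yl)cyclohex-3-en-1-yl 4-methoxy-3,5-bis(3-methylbut-2-en-1-yl)benzoate (target)
Conditions: 17 (2.5 equiv), Pd(PPh3)4 (10 mol%), DMF, 90 °C
Reagents that add atoms: none
Why: Twofold Stille coupling of the aryl dibromide should install both prenyl groups through the α-carbon of the allylstannane, while Pd(0) does not ionise the homoallylic tertiary ester and the ring alkene is inert.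

Compound list
1 | D-allylglycine, (2R)-2-aminopent-4-enoic acid | N[C@H](CC=C)C(=O)O | starting material
2 | (2R)-2-hydroxypent-4-enoic acid | O[C@H](CC=C)C(=O)O | intermediate
3 | pivalaldehyde (2,2-dimethylpropanal) | CC(C)(C)C=O | starting material
4 | (2R,5R)-2-tert-butyl-5-(prop-2-en-1-yl)-1,3-dioxolan-4-one | C=CC[C@H]1O[C@@H](C(C)(C)C)OC1=O | intermediate
5 | 3-methylbut-3-en-1-ol | CC(=C)CCO | starting material
6 | 3-methylbut-3-en-1-yl trifluoromethanesulfonate | CC(=C)CCOS(=O)(=O)C(F)(F)F | intermediate
7 | lithium (2R)-2-tert-butyl-5-(prop-2-en-1-yl)-1,3-dioxol-4-olate | [Li+].[O-]C1=C(CC=C)O[C@@H](C(C)(C)C)O1 | intermediate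
8 | (2R,5R)-2-tert-butyl-5-(3-methylbut-3-en-1-yl)-5-(prop-2-en-1-yl)-1,3-dioxolan-4-one | C=CC[C@@]1(CCC(C)=C)O[C@@H](C(C)(C)C)OC1=O | intermediate
9 | (2R,5R)-2-tert-butyl-8-methyl-1,3-dioxaspiro[4.5]dec-7-en-4-one | CC1=CC[C@@]2(CC1)O[C@@H](C(C)(C)C)OC2=O | intermediate
10 | 1-[(1R)-1-hydroxy-4-methylcyclohex-3-en-1-yl]ethan-1-one | CC1=CC[C@@](CC1)(O)C(C)=O | intermediate
11 | (1R)-4-methyl-1-(prop-1-en-2-yl)cyclohex-3-en-1-ol | CC1=CC[C@@](CC1)(O)C(C)=C | intermediate
12 | (1R)-4-methyl-1-(propan-2-yl)cyclohex-3-en-1-ol, (R)-terpinen-4-ol | CC1=CC[C@@](CC1)(O)C(C)C | intermediate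
13 | 3,5-dibromo-4-methoxybenzoic acid | OC(=O)c1cc(Br)c(OC)c(Br)c1 | starting material
14 | 3,5-dibromo-4-methoxybenzoyl chloride | ClC(=O)c1cc(Br)c(OC)c(Br)c1 | intermediate
15 | lithium (1R)-4-methyl-1-(propan-2-yl)cyclohex-3-en-1-olate | [Li+].[O-][C@@]1(C(C)C)CC=C(C)CC1 | intermediate
16 | (1R)-4-methyl-1-(propan-2-yl)cyclohex-3-en-1-yl 3,5-dibromo-4-methoxybenzoate | COc1c(Br)cc(C(=O)O[C@@]2(C(C)C)CC=C(C)CC2)cc1Br | intermediate
17 | tributyl(3-methylbut-2-en-1-yl)stannane | CCCC[Sn](CCCC)(CCCC)CC=C(C)C | starting material
18 | (1R)-4-methyl-1-(propan-2-yl)cyclohex-3-en-1-yl 4-methoxy-3,5-bis(3-methylbut-2-en-1-yl)benzoate | COc1c(CC=C(C)C)cc(C(=O)O[C@@]2(C(C)C)CC=C(C)CC2)cc1CC=C(C)C | target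

Total step count: 10. Longest linear sequence: 8 (steps 1, 2, 4, 5, 6, 7, 9, 10).

Steps most likely to fail:

Step 4. The tetrasubstituted enolate may alkylate too slowly with the homoallylic triflate, so that elimination of the triflate, O-alkylation or thermal breakdown of the enolate take over; carried-over amine may also stop the Ru catalyst. The fallback sets out from 4: conjugate addition of its lithium enolate to but-3-en-2-one (LDA, THF, −78 °C) should give, again anti to tert-butyl, (2R,5R)-2-tert-butyl-5-(3-oxobutyl)-5-(prop-2-en-1-yl)-1,3-dioxolan-4-one F1. Wittig methylenation of its ketone then gives diene 8 as an isolated compound, and a separate ring-closing metathesis returns to the route at 9.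

Step 6. The basic ylide may enolise the hindered α-hydroxy ketone or trigger an α-ketol shift instead of adding. The fallback sets out from 10: addition of (trimethylsilyl)methyllithium with CeCl3 (non-basic, good for hindered ketones) should give the β-hydroxysilane (1R)-1-[2-hydroxy-1-(trimethylsilyl)propan-2-yl]-4-methylcyclohex-3-en-1-ol F2, and Peterson elimination (KH, THF) returns to the route at 11.

Step 10. Allylic transposition during transmetalation (coupling through the γ-carbon to give 1,1-dimethylallyl groups), a stalled second coupling or protodestannylation may erode the double prenylation. The fallback sets out from 16: Stille coupling with allyltributylstannane, which has no regiochemical ambiguity, should give (1R)-4-methyl-1-(propan-2-yl)cyclohex-3-en-1-yl 4-methoxy-3,5-di(prop-2-en-1-yl)benzoate F3. Cross-metathesis of both allyl groups with 2-methylbut-2-ene (Ru benzylidene catalyst) then returns to the route at 18.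

Further compounds
F1 | step 4 | (2R,5R)-2-tert-butyl-5-(3-oxobutyl)-5-(prop-2-en-1-yl)-1,3-dioxolan-4-one | C=CC[C@@]1(CCC(C)=O)O[C@@H](C(C)(C)C)OC1=O
F2 | step 6 | (1R)-1-[2-hydroxy-1-(trimethylsilyl)propan-2-yl]-4-methylcyclohex-3-en-1-ol | CC1=CC[C@@](CC1)(O)C(C)(O)C[Si](C)(C)C
F3 | step 10 | (1R)-4-methyl-1-(propan-2-yl)cyclohex-3-en-1-yl 4-methoxy-3,5-di(prop-2-en-1-yl)benzoate | COc1c(CC=C)cc(C(=O)O[C@@]2(C(C)C)CC=C(C)CC2)cc1CC=C
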